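**Plan**

1. The target is read as: upper unit 2R,3S,4R (2,3-trans, 3,4-trans), lower unit 2S,3S (2,3-cis), with the upper C4 bonded to C6 of the lower ring A.
2. Retrosynthetic cuts, in order: the aryl ether bond O1–C8a of the lower unit (its ring C, made last); upper C4–lower C6 (Suzuki coupling of a flav-3-en-4-yl triflate with an arylboronate); the lower C2–aryl carbinol bond (aryl Grignard reagent plus α-benzyloxy aldehyde); the upper C2–aryl bond (conjugate arylation of a chromone).
3. Forward: chromone → (S)-flavanone → enol triflate (upper rings A, C and B in place); L-tyrosine → brominated open-chain lower unit → boronate; coupling; hydroboration; desilylation; closure of the lower ring C; hydrogenolysis.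
4. Stereochemistry: upper C2 comes from the chiral palladium catalyst, upper C3 and C4 from hydroboration anti to the C2 aryl group. Lower C3 comes from L-tyrosine and lower C2 from chelation-controlled addition; both are kept in the ring closure because the aryl–oxygen bond, not the benzylic carbon–oxygen bond, is formed (syn chain gives the 2,3-cis ring).
5. Enabling feature: in ring A of the lower unit the 7-OH is para to C4a and meta to C8a, so the open-chain precursor is a para-alkylphenol. Two-electron oxidation turns it into a cyclohexa-2,5-dienone in which C8a is an enone β-carbon placed 6-exo to the C2 hydroxyl; loss of methanol after the oxa-Michael closure restores the arene and the free 7-OH. The flavanyl group already ortho to that phenol steers the attack to the remote β-carbon and so fixes the 4→6 link.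

Key step: step 15

Assumption: in step 2 the ligand antipode is chosen to deliver the aryl group to the enone face that gives (2S); by analogy with carbocyclic enones this is taken to be the (R)-ligand, and the (S)-ligand is used if the sense proves opposite.

**Route**

Step 1
Reactants: 1 7-hydroxy-4H-chromen-4-one
Product: 2 7-(benzyloxy)-4H-chromen-4-one
Conditions: BnBr, K2CO3, DMF, rt
Reagents that add atoms: benzyl bromide, BrCc1ccccc1
Why: Williamson ether synthesis on the acidic 7-phenol (a vinylogous acid), with a carbonate base too weak to open the pyrone ring.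

Step 2
Reactants: 2 7-(benzyloxy)-4H-chromen-4-one; 3 [3,4-bis(benzyloxy)phenyl]boronic acid
Product: 4 (2S)-7-(benzyloxy)-2-[3,4-bis(benzyloxy)phenyl]-2,3-dihydro-4H-chromen-4-one
Conditions: Pd(OCOCF3)2 (5 mol %), (R)-t-BuPyOx (6 mol %), NH4PF6 (30 mol %), H2O (5 equiv), ClCH2CH2Cl, 60 °C
Reagents that add atoms: none
Why: Asymmetric conjugate arylation (palladium-catalysed 1,4-addition of an arylboronic acid to the chromone enone), in which an aryl–palladium species (divalent palladium) inserts C2=C3 and the palladium enolate is protonated, the pyridine–oxazoline ligand selecting the enone face and so setting C2 as S.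

Step 3
Reactants: 4 (2S)-7-(benzyloxy)-2-[3,4-bis(benzyloxy)phenyl]-2,3-dihydro-4H-chromen-4-one
Product: 5 (2S)-7-(benzyloxy)-2-[3,4-bis(benzyloxy)phenyl]-2H-chromen-4-yl trifluoromethanesulfonate
Conditions: KN(SiMe3)2, THF, −78 °C; then N-(5-chloropyridin-2-yl)bis(trifluoromethanesulfonyl)imide, −78 °C
Reagents that add atoms: N-(5-chloropyridin-2-yl)-1,1,1-trifluoro-N-(trifluoromethylsulfonyl)methanesulfonamide, O=S(=O)(N(c1ccc(Cl)cn1)S(=O)(=O)C(F)(F)F)C(F)(F)F
Why: Kinetic enolate formation and O-sulfonylation (enol triflate synthesis); at −78 °C β-elimination of the ring oxygen should be slow because the C2–O1 bond lies near the plane of the enolate, so C2 should keep its configuration.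

Step 4
Reactants: 6 L-tyrosine
Product: 7 (S)-2-hydroxy-3-(4-hydroxyphenyl)propanoic acid
Conditions: NaNO2, 1 M H2SO4 (aq.), 0 °C to rt
Reagents that add atoms: water, O
Why: Diazotisation of the α-amino acid, in which the carboxylate displaces N2 to an α-lactone that water opens (double inversion), so the hydroxy acid keeps the S configuration.

Step 5
Reactants: 7 (S)-2-hydroxy-3-(4-hydroxyphenyl)propanoic acid
Product: 8 methyl (S)-2-hydroxy-3-(4-hydroxyphenyl)propanoate
Conditions: MeOH, H2SO4 (cat.), reflux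
Reagents that add atoms: methanol, CO
Why: Fischer esterification, which does not involve the stereocentre.

Step 6
Reactants: 8 methyl (S)-2-hydroxy-3-(4-hydroxyphenyl)propanoate
Product: 9 methyl (S)-3-(3-bromo-4-hydroxyphenyl)-2-hydroxypropanoate
Conditions: NBS (1.0 equiv), MeCN, 0 °C
Reagents that add atoms: N-bromosuccinimide, O=C1CCC(=O)N1Br
Why: Electrophilic aromatic bromination directed ortho to the phenol (para position blocked), one equivalent of reagent limiting dibromination.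

Step 7
Reactants: 9 methyl (S)-3-(3-bromo-4-hydroxyphenyl)-2-hydroxypropanoate
Product: 10 methyl (S)-3-[3-bromo-4-(tert-butyldimethylsilyloxy)phenyl]-2-hydroxypropanoate
Conditions: TBSCl (1.05 equiv), imidazole, CH2Cl2, 0 °C
Reagents that add atoms: tert-butyldimethylsilyl chloride, CC(C)(C)[Si](C)(C)Cl
Why: Silyl ether formation, the more acidic and less hindered phenol reacting before the secondary α-hydroxy ester hydroxyl.

Step 8
Reactants: 10 methyl (S)-3-[3-bromo-4-(tert-butyldimethylsilyloxy)phenyl]-2-hydroxypropanoate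
Product: 11 methyl (S)-2-(benzyloxy)-3-[3-bromo-4-(tert-butyldimethylsilyloxy)phenyl]propanoate
Conditions: BnBr, Ag2O, Et2O, rt, dark
Reagents that add atoms: benzyl bromide, BrCc1ccccc1
Why: Silver oxide-mediated O-benzylation (a neutral Williamson variant) that avoids enolisation of the α-oxy ester, so the stereocentre should not racemise.

Step 9
Reactants: 11 methyl (S)-2-(benzyloxy)-3-[3-bromo-4-(tert-butyldimethylsilyloxy)phenyl]propanoate
Product: 12 (S)-2-(benzyloxy)-3-[3-bromo-4-(tert-butyldimethylsilyloxy)phenyl]propanal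
Conditions: i-Bu2AlH, CH2Cl2, −78 °C; aq. potassium sodium tartrate; used crude
Reagents that add atoms: none
Why: Partial reduction of the ester through a tetrahedral aluminium hemiacetal that is stable at −78 °C, the aldehyde being used at once to avoid α-epimerisation.

Step 10
Reactants: 12 (S)-2-(benzyloxy)-3-[3-bromo-4-(tert-butyldimethylsilyloxy)phenyl]propanal; 13 4-bromo-1,2-bis(benzyloxy)benzene
Product: 15 (1S,2S)-2-(benzyloxy)-1-[3,4-bis(benzyloxy)phenyl]-3-[3-bromo-4-(tert-butyldimethylsilyloxy)phenyl]propan-1-ol, via aryl Grignard reagent 14 (not isolated)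
Conditions: Mg, THF, rt (13 to 14); 12, MgBr2·OEt2, CH2Cl2, −78 °C, then 14, −78 °C
Reagents that add atoms: none
Why: Grignard addition under Cram chelate control, magnesium bridging the aldehyde oxygen and the α-benzyloxy oxygen so that the aryl group attacks from the face of the α-hydrogen and sets the new carbinol centre as S (syn to the benzyloxy group).

Step 11
Reactants: 15 (1S,2S)-2-(benzyloxy)-1-[3,4-bis(benzyloxy)phenyl]-3-[3-bromo-4-(tert-butyldimethylsilyloxy)phenyl]propan-1-ol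
Product: 16 (1S,2S)-2-(benzyloxy)-1-[3,4-bis(benzyloxy)phenyl]-3-[4-(tert-butyldimethylsilyloxy)-3-(4,4,5,5-tetramethyl-1,3,2-dioxaborolan-2-yl)phenyl]propan-1-ol
Conditions: B2pin2, Pd(dppf)Cl2 (5 mol %), KOAc, 1,4-dioxane, 85 °C
Reagents that add atoms: bis(pinacolato)diboron, CC1(C)OB(B2OC(C)(C)C(C)(C)O2)OC1(C)C
Why: Miyaura borylation of the aryl bromide under weakly basic conditions that tolerate the free alcohol and the aryl silyl ether.

Step 12
Reactants: 5 (2S)-7-(benzyloxy)-2-[3,4-bis(benzyloxy)phenyl]-2H-chromen-4-yl trifluoromethanesulfonate; 16 (1S,2S)-2-(benzyloxy)-1-[3,4-bis(benzyloxy)phenyl]-3-[4-(tert-butyldimethylsilyloxy)-3-(4,4,5,5-tetramethyl-1,3,2-dioxaborolan-2-yl)phenyl]propan-1-ol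
Product: 17 (1S,2S)-2-(benzyloxy)-1-[3,4-bis(benzyloxy)phenyl]-3-{3-[(2S)-7-(benzyloxy)-2-[3,4-bis(benzyloxy)phenyl]-2H-chromen-4-yl]-4-(tert-butyldimethylsilyloxy)phenyl}propan-1-ol
Conditions: Pd(OAc)2 (5 mol %), SPhos (10 mol %), K3PO4, THF/H2O (10:1), 45 °C
Reagents that add atoms: none
Why: Suzuki–Miyaura coupling of the enol triflate with the arylboronate, which forms the upper C4–aryl bond (the future 4→6 link) regiospecifically and leaves all stereocentres untouched.

Step 13
Reactants: 17 (1S,2S)-2-(benzyloxy)-1-[3,4-bis(benzyloxy)phenyl]-3-{3-[(2S)-7-(benzyloxy)-2-[3,4-bis(benzyloxy)phenyl]-2H-chromen-4-yl]-4-(tert-butyldimethylsilyloxy)phenyl}propan-1-ol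
Product: 18 (2R,3S,4S)-7-(benzyloxy)-2-[3,4-bis(benzyloxy)phenyl]-4-{5-[(2S,3S)-2-(benzyloxy)-3-[3,4-bis(benzyloxy)phenyl]-3-hydroxypropyl]-2-(tert-butyldimethylsilyloxy)phenyl}chroman-3-ol (2,3-trans, 3,4-trans; C4 is spatially as in the target, the descriptor changing only through the silyl ether)
Conditions: BH3·THF (excess), THF, 0 °C to rt; then 30% H2O2, aq. NaOAc, 0 °C to rt
Reagents that add atoms: hydrogen peroxide, OO
Why: Hydroboration–oxidation, with syn addition of H–B across the trisubstituted styrenic C3=C4 bond, boron going to the less substituted C3 from the face anti to the C2 aryl group and oxidation proceeding with retention, so that C2 sets both C3 (hydroxyl trans to the C2 aryl) and C4 (aryl trans to the hydroxyl).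

Step 14
Reactants: 18 (2R,3S,4S)-7-(benzyloxy)-2-[3,4-bis(benzyloxy)phenyl]-4-{5-[(2S,3S)-2-(benzyloxy)-3-[3,4-bis(benzyloxy)phenyl]-3-hydroxypropyl]-2-(tert-butyldimethylsilyloxy)phenyl}chroman-3-ol
Product: 19 (2R,3S,4R)-7-(benzyloxy)-2-[3,4-bis(benzyloxy)phenyl]-4-{5-[(2S,3S)-2-(benzyloxy)-3-[3,4-bis(benzyloxy)phenyl]-3-hydroxypropyl]-2-hydroxyphenyl}chroman-3-ol
Conditions: Bu4NF, AcOH, THF, 0 °C
Reagents that add atoms: none
Why: Fluoride cleavage of the aryl silyl ether, buffered with acetic acid so that the phenoxide is not exposed, releases the single free phenol and leaves the benzyl ethers and alcohols unchanged.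

Step 15
Reactants: 19 (2R,3S,4R)-7-(benzyloxy)-2-[3,4-bis(benzyloxy)phenyl]-4-{5-[(2S,3S)-2-(benzyloxy)-3-[3,4-bis(benzyloxy)phenyl]-3-hydroxypropyl]-2-hydroxyphenyl}chroman-3-ol
Product: 22 (2R,3S,4R)-7-(benzyloxy)-2-[3,4-bis(benzyloxy)phenyl]-4-[(2S,3S)-3-(benzyloxy)-2-[3,4-bis(benzyloxy)phenyl]-7-hydroxychroman-6-yl]chroman-3-ol, via quinol methyl ether dienone 20 (not isolated), via bicyclic oxa-Michael adduct 21 (not isolated)
Conditions: PhI(OAc)2 (1.05 equiv), MeOH/CH2Cl2 (4:1), 0 °C; evaporation; then camphorsulfonic acid (20 mol %), CH2Cl2, 0 °C to rt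
Reagents that add atoms: none
Why: Proposed new method: the trivalent iodine reagent oxidises the only free phenol (ring A of the lower unit) and methanol adds para, at C4a, to give the 4-methoxycyclohexa-2,5-dienone 20, in which C8a has become an enone β-carbon; acid then promotes attack of the lower C2 hydroxyl on C8a (oxa-Michael addition) to give 21, whose dienol loses methanol through an arenium ion and then the proton on C8a, so that the arene returns with the new aryl ether in place (a net dehydrogenative C–H etherification meta to the phenol). The closest known reaction types are the oxidative dearomatisation of para-alkylphenols to quinol ethers, the intramolecular oxa-Michael addition of tethered alcohols to such dienones, and the dearomatisation–conjugate addition–rearomatisation sequences used for meta-functionalisation of para-substituted phenols and anilines. The pyran ring closes in the 6-exo-trig mode (O1, C2, C3, C4, C4a, C8a of the lower unit). No new stereocentre survives, because C4a and C8a return to sp2, and lower C2 and C3 are not touched since the aryl–oxygen and not the benzylic carbon–oxygen bond is made, so the syn chain becomes the 2,3-cis ring. The step needs site selectivity between the two dienone β-carbons C8a and C5 (which decides 4→6 against 4→8 connectivity) and chemoselectivity among the hydroxyl groups: the flavanyl group on C6 makes the C5=C6 enone α-substituted, less electrophilic and shielded, the lower C3 oxygen is a benzyl ether and cannot close a five-membered ring, and the upper C3 hydroxyl could reach C5 only in a 5-endo mode. Only one phenol is oxidised because every other phenol is a benzyl ether.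

Step 16
Reactants: 22 (2R,3S,4R)-7-(benzyloxy)-2-[3,4-bis(benzyloxy)phenyl]-4-[(2S,3S)-3-(benzyloxy)-2-[3,4-bis(benzyloxy)phenyl]-7-hydroxychroman-6-yl]chroman-3-ol
Product: 23 (2R,3S,4R)-2-(3,4-dihydroxyphenyl)-4-[(2S,3S)-2-(3,4-dihydroxyphenyl)-3,7-dihydroxychroman-6-yl]chroman-3,7-diol (CNP0187520.2)
Conditions: H2 (1 atm), Pd(OH)2 on carbon, THF/MeOH (1:1), rt
Reagents that add atoms: none
Why: Hydrogenolysis of the six benzyl ethers (five aryl, one secondary alkyl), the cyclic benzylic C2–O1 ethers of the flavan rings being expected to cleave much more slowly at ambient pressure, so no stereocentre is affected.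

**Compound list**

1 | 7-hydroxy-4H-chromen-4-one | O=c1ccoc2cc(O)ccc12 | starting material
2 | 7-(benzyloxy)-4H-chromen-4-one | O=c1ccoc2cc(OCc3ccccc3)ccc12 | intermediate
3 | [3,4-bis(benzyloxy)phenyl]boronic acid | OB(O)c1ccc(OCc2ccccc2)c(OCc2ccccc2)c1 | starting material
4 | (2S)-7-(benzyloxy)-2-[3,4-bis(benzyloxy)phenyl]-2,3-dihydro-4H-chromen-4-one | O=C1C[C@@H](c2ccc(OCc3ccccc3)c(OCc3ccccc3)c2)Oc2cc(OCc3ccccc3)ccc21 | intermediate
5 | (2S)-7-(benzyloxy)-2-[3,4-bis(benzyloxy)phenyl]-2H-chromen-4-yl trifluoromethanesulfonate | O=S(=O)(OC1=C[C@@H](c2ccc(OCc3ccccc3)c(OCc3ccccc3)c2)Oc2cc(OCc3ccccc3)ccc21)C(F)(F)F | intermediate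
6 | L-tyrosine, (S)-2-amino-3-(4-hydroxyphenyl)propanoic acid | N[C@@H](Cc1ccc(O)cc1)C(=O)O | starting material
7 | (S)-2-hydroxy-3-(4-hydroxyphenyl)propanoic acid | O[C@@H](Cc1ccc(O)cc1)C(=O)O | intermediate
8 | methyl (S)-2-hydroxy-3-(4-hydroxyphenyl)propanoate | COC(=O)[C@@H](O)Cc1ccc(O)cc1 | intermediate
9 | methyl (S)-3-(3-bromo-4-hydroxyphenyl)-2-hydroxypropanoate | COC(=O)[C@@H](O)Cc1ccc(O)c(Br)c1 | intermediate
10 | methyl (S)-3-[3-bromo-4-(tert-butyldimethylsilyloxy)phenyl]-2-hydroxypropanoate | COC(=O)[C@@H](O)Cc1ccc(O[Si](C)(C)C(C)(C)C)c(Br)c1 | intermediate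
11 | methyl (S)-2-(benzyloxy)-3-[3-bromo-4-(tert-butyldimethylsilyloxy)phenyl]propanoate | COC(=O)[C@@H](OCc1ccccc1)Cc1ccc(O[Si](C)(C)C(C)(C)C)c(Br)c1 | intermediate
12 | (S)-2-(benzyloxy)-3-[3-bromo-4-(tert-butyldimethylsilyloxy)phenyl]propanal | O=C[C@@H](OCc1ccccc1)Cc1ccc(O[Si](C)(C)C(C)(C)C)c(Br)c1 | intermediate
13 | 4-bromo-1,2-bis(benzyloxy)benzene | Brc1ccc(OCc2ccccc2)c(OCc2ccccc2)c1 | starting material
14 | [3,4-bis(benzyloxy)phenyl]magnesium bromide | Br[Mg]c1ccc(OCc2ccccc2)c(OCc2ccccc2)c1 | intermediate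
15 | (1S,2S)-2-(benzyloxy)-1-[3,4-bis(benzyloxy)phenyl]-3-[3-bromo-4-(tert-butyldimethylsilyloxy)phenyl]propan-1-ol | O[C@@H](c1ccc(OCc2ccccc2)c(OCc2ccccc2)c1)[C@@H](OCc1ccccc1)Cc1ccc(O[Si](C)(C)C(C)(C)C)c(Br)c1 | intermediate
16 | (1S,2S)-2-(benzyloxy)-1-[3,4-bis(benzyloxy)phenyl]-3-[4-(tert-butyldimethylsilyloxy)-3-(4,4,5,5-tetramethyl-1,3,2-dioxaborolan-2-yl)phenyl]propan-1-ol | O[C@@H](c1ccc(OCc2ccccc2)c(OCc2ccccc2)c1)[C@@H](OCc1ccccc1)Cc1ccc(O[Si](C)(C)C(C)(C)C)c(B2OC(C)(C)C(C)(C)O2)c1 | intermediate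
17 | (1S,2S)-2-(benzyloxy)-1-[3,4-bis(benzyloxy)phenyl]-3-{3-[(2S)-7-(benzyloxy)-2-[3,4-bis(benzyloxy)phenyl]-2H-chromen-4-yl]-4-(tert-butyldimethylsilyloxy)phenyl}propan-1-ol | O[C@@H](c1ccc(OCc2ccccc2)c(OCc2ccccc2)c1)[C@@H](OCc1ccccc1)Cc1ccc(O[Si](C)(C)C(C)(C)C)c(C2=C[C@@H](c3ccc(OCc4ccccc4)c(OCc4ccccc4)c3)Oc3cc(OCc4ccccc4)ccc32)c1 | intermediate
18 | (2R,3S,4S)-7-(benzyloxy)-2-[3,4-bis(benzyloxy)phenyl]-4-{5-[(2S,3S)-2-(benzyloxy)-3-[3,4-bis(benzyloxy)phenyl]-3-hydroxypropyl]-2-(tert-butyldimethylsilyloxy)phenyl}chroman-3-ol (2,3-trans, 3,4-trans) | O[C@@H](c1ccc(OCc2ccccc2)c(OCc2ccccc2)c1)[C@@H](OCc1ccccc1)Cc1ccc(O[Si](C)(C)C(C)(C)C)c([C@H]2[C@H](O)[C@@H](c3ccc(OCc4ccccc4)c(OCc4ccccc4)c3)Oc3cc(OCc4ccccc4)ccc32)c1 | intermediate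
19 | (2R,3S,4R)-7-(benzyloxy)-2-[3,4-bis(benzyloxy)phenyl]-4-{5-[(2S,3S)-2-(benzyloxy)-3-[3,4-bis(benzyloxy)phenyl]-3-hydroxypropyl]-2-hydroxyphenyl}chroman-3-ol | O[C@@H](c1ccc(OCc2ccccc2)c(OCc2ccccc2)c1)[C@@H](OCc1ccccc1)Cc1ccc(O)c([C@H]2[C@H](O)[C@@H](c3ccc(OCc4ccccc4)c(OCc4ccccc4)c3)Oc3cc(OCc4ccccc4)ccc32)c1 | intermediate
20 | quinol methyl ether of 19: 2-[7-(benzyloxy)-2-[3,4-bis(benzyloxy)phenyl]-3-hydroxychroman-4-yl]-4-[(2S,3S)-2-(benzyloxy)-3-[3,4-bis(benzyloxy)phenyl]-3-hydroxypropyl]-4-methoxycyclohexa-2,5-dien-1-one (chroman stereocentres as in 19; both epimers at the methoxy-bearing carbon) | COC1(C[C@H](OCc2ccccc2)[C@@H](O)c2ccc(OCc3ccccc3)c(OCc3ccccc3)c2)C=CC(=O)C([C@H]2[C@H](O)[C@@H](c3ccc(OCc4ccccc4)c(OCc4ccccc4)c3)Oc3cc(OCc4ccccc4)ccc32)=C1 | intermediate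
21 | oxa-Michael adduct: (2S,3S)-3-(benzyloxy)-2-[3,4-bis(benzyloxy)phenyl]-6-[7-(benzyloxy)-2-[3,4-bis(benzyloxy)phenyl]-3-hydroxychroman-4-yl]-4a-methoxy-2,3,4,4a,8,8a-hexahydro-7H-chromen-7-one (upper chroman stereocentres as in 19; cis ring fusion, epimers at the two ring-fusion carbons) | COC12C[C@H](OCc3ccccc3)[C@H](c3ccc(OCc4ccccc4)c(OCc4ccccc4)c3)OC1CC(=O)C([C@H]1[C@H](O)[C@@H](c3ccc(OCc4ccccc4)c(OCc4ccccc4)c3)Oc3cc(OCc4ccccc4)ccc31)=C2 | intermediate
22 | (2R,3S,4R)-7-(benzyloxy)-2-[3,4-bis(benzyloxy)phenyl]-4-[(2S,3S)-3-(benzyloxy)-2-[3,4-bis(benzyloxy)phenyl]-7-hydroxychroman-6-yl]chroman-3-ol | c1ccc(COc2ccc3c(c2)O[C@H](c2ccc(OCc4ccccc4)c(OCc4ccccc4)c2)[C@@H](O)[C@@H]3c2cc3c(cc2O)O[C@@H](c2ccc(OCc4ccccc4)c(OCc4ccccc4)c2)[C@@H](OCc2ccccc2)C3)cc1 | intermediate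
23 | (2R,3S,4R)-2-(3,4-dihydroxyphenyl)-4-[(2S,3S)-2-(3,4-dihydroxyphenyl)-3,7-dihydroxychroman-6-yl]chroman-3,7-diol | Oc1ccc2c(c1)O[C@H](c1ccc(O)c(O)c1)[C@@H](O)[C@@H]2c1cc2c(cc1O)O[C@@H](c1ccc(O)c(O)c1)[C@@H](O)C2 | target

**Count and risks**

Total step count: 16. Longest linear sequence: 13 steps (steps 4 to 16, from L-tyrosine).

Steps most likely to fail:

1. Step 15. The oxidation may be diverted to loss of the benzylic hydrogen at the upper C4 (quinone methide formation) instead of para-methoxylation. The conjugate addition may occur at the substituted β-carbon or with external methanol. The acid may ionise the benzylic carbinol before ring closure, or rearomatisation may stall at the adduct. The fallback uses known chemistry, closes the ring before the two halves are joined, sets out from 15 and comes back at 22. Treatment of 15 with lithium 2,2,6,6-tetramethylpiperidide (THF, −78 °C to 0 °C) should generate the aryne between the brominated carbon and its unsubstituted neighbour; the lithium alkoxide adds to the aryne carbon next to the chain (cine-substitution, six-membered ring, carbinol configuration retained) and protonation gives (2S,3S)-3-(benzyloxy)-2-[3,4-bis(benzyloxy)phenyl]-7-(tert-butyldimethylsilyloxy)chroman F1. NBS (CH2Cl2, −20 °C) should brominate F1 para to the ring oxygen to give the 6-bromo chroman F2. Miyaura borylation (B2pin2, Pd(dppf)Cl2, KOAc) gives the 6-boronate F3. Suzuki coupling of F3 with triflate 5 (Pd(OAc)2, SPhos, K3PO4) gives the flav-3-ene-linked chroman F4. Hydroboration–oxidation as in step 13 gives the silyl ether of the protected dimer F5, and Bu4NF/AcOH then gives 22.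

2. Step 10. Facial selectivity may be poor if non-chelated addition competes in the presence of THF, and the α-benzyloxy aldehyde may epimerise. The fallback sets out from 15 (taken together with its carbinol epimer) and comes back at 15. Oxidation with 1,1,1-triacetoxy-1,1-dihydro-1,2-benziodoxol-3(1H)-one (DMP, CH2Cl2) gives the ketone (S)-2-(benzyloxy)-1-[3,4-bis(benzyloxy)phenyl]-3-[3-bromo-4-(tert-butyldimethylsilyloxy)phenyl]propan-1-one F6. Noyori-type asymmetric transfer hydrogenation with RuCl(p-cymene)[(R,R)-TsDPEN] in HCO2H/Et3N then sets the carbinol centre under catalyst control and returns 15.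

3. Step 12. The electron-rich ortho-silyloxy arylboronate may undergo protodeboronation, the aqueous base may remove the silyl ether, and the enol triflate may hydrolyse before transmetalation. The fallback exchanges the roles of the partners, sets out from 5 and comes back at 17, and bypasses 16. Miyaura borylation of 5 (B2pin2, PdCl2(PPh3)2, PPh3, KOPh, toluene, 50 °C) gives (2S)-2-[7-(benzyloxy)-2-[3,4-bis(benzyloxy)phenyl]-2H-chromen-4-yl]-4,4,5,5-tetramethyl-1,3,2-dioxaborolane F7. Suzuki coupling of F7 with bromide 15 (Pd(OAc)2, SPhos, K3PO4, toluene/H2O) gives 17.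

**Further compounds**

F1 | step 15 | (2S,3S)-3-(benzyloxy)-2-[3,4-bis(benzyloxy)phenyl]-7-(tert-butyldimethylsilyloxy)chroman | CC(C)(C)[Si](C)(C)Oc1ccc2c(c1)O[C@@H](c1ccc(OCc3ccccc3)c(OCc3ccccc3)c1)[C@@H](OCc1ccccc1)C2
F2 | step 15 | (2S,3S)-3-(benzyloxy)-2-[3,4-bis(benzyloxy)phenyl]-6-bromo-7-(tert-butyldimethylsilyloxy)chroman | Brc1cc2c(cc1O[Si](C)(C)C(C)(C)C)O[C@@H](c1ccc(OCc3ccccc3)c(OCc3ccccc3)c1)[C@@H](OCc1ccccc1)C2
F3 | step 15 | (2S,3S)-3-(benzyloxy)-2-[3,4-bis(benzyloxy)phenyl]-7-(tert-butyldimethylsilyloxy)-6-(4,4,5,5-tetramethyl-1,3,2-dioxaborolan-2-yl)chroman | CC1(C)OB(OC1(C)C)c1cc2c(cc1O[Si](C)(C)C(C)(C)C)O[C@@H](c1ccc(OCc3ccccc3)c(OCc3ccccc3)c1)[C@@H](OCc1ccccc1)C2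
F4 | step 15 | (2S,3S)-3-(benzyloxy)-2-[3,4-bis(benzyloxy)phenyl]-6-[(2S)-7-(benzyloxy)-2-[3,4-bis(benzyloxy)phenyl]-2H-chromen-4-yl]-7-(tert-butyldimethylsilyloxy)chroman | c1ccc(COc2ccc3c(c2)O[C@H](c2ccc(OCc4ccccc4)c(OCc4ccccc4)c2)C=C3c2cc3c(cc2O[Si](C)(C)C(C)(C)C)O[C@@H](c2ccc(OCc4ccccc4)c(OCc4ccccc4)c2)[C@@H](OCc2ccccc2)C3)cc1
F5 | step 15 | (2R,3S,4S)-7-(benzyloxy)-2-[3,4-bis(benzyloxy)phenyl]-4-[(2S,3S)-3-(benzyloxy)-2-[3,4-bis(benzyloxy)phenyl]-7-(tert-butyldimethylsilyloxy)chroman-6-yl]chroman-3-ol (silyl ether of 22; C4 spatially as in 22) | c1ccc(COc2ccc3c(c2)O[C@H](c2ccc(OCc4ccccc4)c(OCc4ccccc4)c2)[C@@H](O)[C@@H]3c2cc3c(cc2O[Si](C)(C)C(C)(C)C)O[C@@H](c2ccc(OCc4ccccc4)c(OCc4ccccc4)c2)[C@@H](OCc2ccccc2)C3)cc1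
F6 | step 10 | (S)-2-(benzyloxy)-1-[3,4-bis(benzyloxy)phenyl]-3-[3-bromo-4-(tert-butyldimethylsilyloxy)phenyl]propan-1-one | O=C(c1ccc(OCc2ccccc2)c(OCc2ccccc2)c1)[C@@H](OCc1ccccc1)Cc1ccc(O[Si](C)(C)C(C)(C)C)c(Br)c1
F7 | step 12 | (2S)-2-[7-(benzyloxy)-2-[3,4-bis(benzyloxy)phenyl]-2H-chromen-4-yl]-4,4,5,5-tetramethyl-1,3,2-dioxaborolane | CC1(C)OB(OC1(C)C)C1=C[C@@H](c2ccc(OCc3ccccc3)c(OCc3ccccc3)c2)Oc2cc(OCc3ccccc3)ccc21
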